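The closed vessel turns starting material into bis adduct, and each bis adduct takes two reagent per starting material.

in all of them: starting material 0.24 M
- summer: reagent 0.068 M; capture agent 0.012 M; run made earlier
- midnight: reagent 0.79 M; capture agent 0.012 M; run made earlier
- Saturday's: reagent 0.120 M; capture agent 0.0120 M; time 50 min
- Wednesday's: reagent 0.480 M; capture agent 0.0120 M; time 50 min
- Monday's: reagent 0.960 M; capture agent 0.0120 M; time 50 min

| run | time / min | bis adduct / % | starting material / % |
|---|---|---|---|
| summer | 1.33 | 0.8 | 92.6 |
| summer | 4.00 | 1.9 | 84.2 |
| summer | 8.00 | 3.5 | 79.2 |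
| summer | 10.0 | 3.2 | 78.0 |
| summer | 15.0 | 4.3 | 76.6 |
| summer | 20.0 | 3.9 | 76.1 |
| summer | 25.0 | 4.1 | 76.0 |
| midnight | 2.00 | 38.8 | 29.8 |
| midnight | 3.00 | 53.4 | 18.7 |
| midnight | 5.00 | 70.0 | 8.2 |
| midnight | 8.00 | 79.8 | 2.9 |
| midnight | 10.0 | 83.2 | 1.8 |
| midnight | 15.0 | 85.4 | 1.1 |
| midnight | 25.0 | 86.6 | 0 |

(standard deviation of a reading: 0.3 percentage points)



1. amount of bis adduct at the end, in percent of the starting material charged, for each flask in turn (Saturday's, Wednesday's, Monday's)

How fast does reagent act? In the midnight run, starting material falls to 29.8% by 2.00 min while reagent averages 2.75 per starting material. So starting material decays at 0.220 min⁻¹ per unit of that ratio.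

How high can bis adduct go? The midnight run levels at 86.6% with starting material at 0%, and this reckoning takes that as the ceiling.

Which flask has enough reagent? Saturday's holds 0.500 per starting material, a quarter of the need, so reagent is the limiting reagent. Scaling the summer reading with the square of the charge gives about 12.8%.

Wednesday's holds exactly the need, so reagent and open sites fall together and the decay is hyperbolic. It holds 22.0 lifetimes; this count of lifetimes, rate times reagent per starting material times run time, leaves one over one plus the count, 4.34% of the reagent. Taking twice that share of starting material as unfinished, this reckoning gives 79.1% for Wednesday's flask.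

Monday's keeps an excess of 2.00 per starting material, which gives the same count, now exponential, so this reckoning puts Monday's flask at the ceiling of 86.6%.

The forecast says 11%, 73% and 90%, holding of Monday's flask that “reagent stays high”. This reckoning gave 12.8%, 79.1% and 86.6% instead.

The flasks give 10.1%, 80.2% and 86.9%.

    starting material + reagent → single product (k = 0.0160 L mol⁻¹ s⁻¹)
    reagent + single product → bis adduct (k = 0.0240 L mol⁻¹ s⁻¹)
    bis adduct ⇌ isomer of the product (K = 0.140, k = 0.00490 s⁻¹)
    single product + capture agent → trapped intermediate (k = 0.0140 L mol⁻¹ s⁻¹)

Bis adduct and isomer of the product relax by their own step, both ways together, with a half-life of 0.290 min in Saturday's flask, shorter than the run of 50 min. Monday's flask ends with 86.9% bis adduct beside 12.2% isomer of the product. Wednesday's reagent left, 5.4% of its charge, corresponds to a count of 17.5, against 22.0 reckoned. Monday's flask, with 50% of its reagent left, holds 0% single product and 0% starting material.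

The data come from a simulation for an exercise; the scatter is artificial.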